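all flasks: D 0.050 M
- dusk: G 0.15 M; temperature 20 °C; the very flask that is asked about, followed so far
- spring: G 0.075 M; temperature 5 °C; run made earlier
- flask: G 0.150 M; temperature 20 °C; time 30 h

| run | time / h | J / % | D / % |
|---|---|---|---|
| dusk | 1.50 | 24.9 | 76.5 |
| dusk | 5.00 | 33.1 | 65.8 |
| dusk | 8.00 | 32.9 | 65.7 |
| dusk | 12.0 | 34.3 | 65.3 |
| dusk | 20.0 | 34.1 | 65.7 |
| dusk | 25.0 | 35.2 | 66.1 |
| spring | 0.333 | 0.8 | 98.7 |
| spring | 0.500 | 1.4 | 98.5 |
| spring | 1.00 | 2.1 | 97.7 |
| spring | 2.00 | 5.7 | 96.0 |
| spring | 3.00 | 7.8 | 92.3 |
| spring | 4.00 | 9.9 | 89.9 |

(each reading ± 0.5 percentage points)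

- J taken out counts as made
- additions bring no volume worth counting

- birch: change nothing and wait 2.5 d more
- maple: at 30 h raise the temperature by 25 K, then wait 2.5 d
- alder: at 30 h add G, 50.0% of the amount charged, then wait 2.5 d
- elm: at 30 h take out 90% of the J then present, then wait 2.5 d

- J, in percent of the D first charged, at 30 h
- what to do for the largest gain in J; "none" if nothing gains more than 2 percentage points (birch / maple / alder / elm / none)
- J present, with what was taken out counted in, in percent of the D first charged, after birch
- J present, with what was taken out counted in, in percent of the D first charged, after alder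

The dusk flask holds 3.00 G for each D charged, so you can keep its books in fractions of the G charge. At 20.0 h J reads 34.1% and D 65.7%, which together make the whole D charge within scatter. J therefore comes from D one for one, and I book one G per J. In the dusk flask J reads 33.1% at 5.00 h and 35.2% at 25.0 h, so it has nearly stopped. The spring run, colder and with less G, is still rising at its last reading.

The ledger, in fractions of the G charge:

G now in J: 11.4%

G the remaining D would need: 21.9%

G not accounted for: 88.6%

Call the first line the return, the share of a G charge that ended up in J. The missing entry is larger than what the remaining D would need. So either that G stands free and the flask rests at a balance, or it went elsewhere and G is the limiting reagent. A stalled J reads the same on both. I bet on the second. On that booking birch, maple and elm bring no new G and alder does, so I choose alder. You then price the alder dose at the same return: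

gain = dose × return × G per D = 17 percentage points

J after alder = 51.2%

The forecast gave 34.2% at 30 h, 34.3% after birch and 44.5% after alder (range 41% to 48%), and chose elm as “the largest gain under equilibrium”.

The flask gives 34.1%, then 34.1% after birch and 84.5% after alder, and the best choice is alder. My choice holds, but my alder figure of 51.2% falls short.

    D + G + J → 2 J (k = 0.400 L² mol⁻² s⁻¹, Ea = 36.0 kJ mol⁻¹)
    D + G → J (k = 4.10 × 10⁻⁴ L mol⁻¹ s⁻¹, Ea = 80.0 kJ mol⁻¹)
    2 G → E (k = 0.00900 L mol⁻¹ s⁻¹, Ea = 46.0 kJ mol⁻¹)
    (constants at 20 °C)

The loss of G to E is why the dusk flask stops: without that step J reaches 100%, against 34.1%. At 30.0 h the flask holds 0.0665 M of E, two G each, which is 88.6% of the G charge, against the 88.6% I booked; free G stands at 0%. The alder dose returned 33.6%, more than the 11.4% of the first charge. In the neighbour flask charged with 0.60 M of G, the return is 5.22%.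

The readings were computed with made-up constants, noise included.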